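The constants describe a round of the catalyst, and the question was what share of that round hangs on the reagent.

    starting material + free catalyst → catalyst intermediate A (k1 = 2800 /M/s)
    catalyst intermediate A ⇌ catalyst intermediate B (K2 = 1.0, k2 = 21 /s)
    reagent + catalyst intermediate B → catalyst intermediate C (k3 = 1800 /M/s)
    catalyst intermediate C ⇌ released group + catalyst intermediate D (K4 = 0.092 M, k4 = 4.9 /s)
    catalyst intermediate D → free catalyst + product (k5 = 1.8 /s)

starting material 0.0020 M; reagent 1.10 equiv; free catalyst 11 mol%

- apparent order in reagent when 20 % of the starting material are converted (percent change of the rate of making product for one percent more reagent charged)

I reckoned one steady turn at 20 % conversion, taking as much reagent gone as starting material and neglecting the return of step 4. Step 3 draws on catalyst intermediate B, but with 1.0 step 2 shares the pool of catalyst intermediates A and B evenly, so step 3 acts on half of that pool. The wait for reagent was therefore 0.617 s. The other steps, taken in series, made up the rest, 1.03 s, which is longer than the wait. Their sum is the round, 1.65 s: the turnover time, the time one catalyst takes per product at steady cycling. One percent more reagent charged, with the same amount used up, raises the reagent present by 1.22 percent and shortens the wait by about as much, so I committed to an order of wait over round times that factor, 0.458.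

The forecast said 0.4, lower than my figure, and called the reagent step “only partly rate-limiting”.

The simulation gave 0.40. At 1.96 s, catalyst intermediate B was being made 1.01 times as fast as it was used, and catalyst intermediate D 0.971 times. Reckoned the same way at 70 percent conversion, the round came to 2.79 s, which put the rate at 0.591 of its value at 20 % conversion; the flask read 0.63.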